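**Retrosynthetic overview**
- Feature: in the bicyclo[3.2.1]octane core (C1 enone carbonyl, C2, C3 styryl carbon, C4 and C5 bridgeheads, C6 catechol-bearing, C7 resorcinol-bearing, C8 bridging ketone) the cyclopentanone ring C4–C8–C5–C6–C7 holds a C6–C7 bond between two benzylic carbons that are both β to C8. With NH inserted between C6 and C7 this ring is the piperidinone of a double Mannich product.
- Key disconnection: C6–C7, formed by loss of N2 from the isodiazene of a 2,4-diaryl-3-azabicyclo[3.3.1]nonan-9-one. Such contractions of 2,6-diarylpiperidines keep the configuration at both carbons, so the amine must be the 2,4-trans isomer (C6 aryl equatorial, C7 aryl axial). It is reached from the kinetic cis amine by epimerising its N-nitroso derivative.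
- C5–C6, C4–C7 and both C–N bonds: a sulfinyl-controlled Mannich addition and an intramolecular Mannich closure on the monoketal of cyclohexane-1,3-dione.
- The C3 ketone becomes the C1(=O)–C2=C3–styryl unit by dehydrogenation, hydroxylation at C1, styryl addition at C3, oxidation and dehydration, with C8 masked as a silyl ether; demethylation is last.
- Ring order: carbocycle C1–C5/C8 (purchased), piperidine ring (step 4), five-membered ring by contraction (step 7).

Key step: step 7

Remarks
- Numbering: the core numbering above is used for all bicyclic compounds; in the azabicycles N lies between C6 and C7; "exo" and "syn to C8" mean the side of the C8 bridge.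
- Assumption: 1,4-dioxaspiro[4.5]decan-7-one (4) is taken as a purchasable starting material.
- Assumption: the sense of induction in step 2 follows the closed, lithium-bridged transition state; if the open mode prevailed, (R)-2-methylpropane-2-sulfinamide would be used instead.
- Assumption: the ketone α-centre in 6, 7 and 9, the C1 carbinol in 23, 24 and 28–29 and the C3 carbinol in 28–30 are transient and are drawn as the expected epimers; either epimer converges.

**Step 1**
Reactants: 1 (S)-2-methylpropane-2-sulfinamide; 2 3,4-dimethoxybenzaldehyde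
Product: 3 (S,E)-N-(3,4-dimethoxybenzylidene)-2-methylpropane-2-sulfinamide
Conditions: Ti(OEt)4 (2 equiv), THF, 23 °C
Reagents that add atoms: none
Why: Lewis acid-mediated condensation of an aryl aldehyde with a primary sulfinamide should give the E-configured N-sulfinyl aldimine without touching the sulfur stereocentre.

**Step 2**
Reactants: 4 1,4-dioxaspiro[4.5]decan-7-one; 3 the sulfinyl imine
Product: 6 (S)-N-[(R)-(3,4-dimethoxyphenyl)(7-oxo-1,4-dioxaspiro[4.5]decan-8-yl)methyl]-2-methylpropane-2-sulfinamide, via lithium enolate 5 (not isolated)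
Conditions: lithium diisopropylamide (1.3 equiv), THF, −78 °C; then 3, −78 °C; AcOH quench
Reagents that add atoms: none
Why: Kinetic deprotonation should take the methylene remote from the quaternary ketal carbon, and the Mannich addition of the lithium enolate through a closed Zimmerman–Traxler transition state, with lithium bridging the enolate and sulfinyl oxygens, should deliver the nucleophile to the Re face of the (S)-sulfinyl imine and set C6 as R, while the adjacent ketone α-centre is epimerisable and does not matter.

**Step 3**
Reactants: 6 the sulfinamide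
Product: 7 (R)-(3,4-dimethoxyphenyl)(7-oxo-1,4-dioxaspiro[4.5]decan-8-yl)methanaminium chloride
Conditions: HCl (4 M in dioxane, 2.2 equiv), cyclopentyl methyl ether, 0 °C, 15 min; filtration
Reagents that add atoms: hydrogen chloride, Cl
Why: Acidolysis of the S–N bond by anhydrous HCl is fast at 0 °C, the product leaves solution as an ammonium salt that cannot undergo retro-Mannich cleavage, and the brief water-free exposure should spare the dioxolane, whose ionisation is slowed by the adjacent carbonyl group.

**Step 4**
Reactants: 7 the ammonium chloride; 8 3,5-dimethoxybenzaldehyde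
Product: 10 cis amine: C3-ketal 3-azabicyclo[3.3.1]nonan-9-one with equatorial 3,4-dimethoxyphenyl on C6 and equatorial 3,5-dimethoxyphenyl on C7, via imine 9 (not isolated)
Conditions: NaOAc (1.1 equiv), 4 Å molecular sieves, EtOH, 23 °C then 45 °C
Reagents that add atoms: none
Why: Condensation gives the E-imine, which is attacked by the C4 enol in a six-membered chair transition state (intramolecular Mannich reaction) under the acetate buffer formed in the flask; the ring can only close with both nitrogen-bearing arms axial on the cyclohexanone, which fixes C4 and C5 relative to the equatorial C6 aryl group, and the C7 aryl group, expected equatorial, is reset in step 5.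

**Step 5**
Reactants: 10 the cis amine
Product: 12 trans nitrosamine: N-nitroso derivative with equatorial C6 aryl and axial C7 aryl, via cis nitrosamine 11 (not isolated)
Conditions: t-BuONO (1.5 equiv), THF, 23 °C; then KOt-Bu (0.3 equiv), t-BuOH, 40 °C
Reagents that add atoms: tert-butyl nitrite, CC(C)(C)ON=O
Why: Nitrosyl transfer gives the nitrosamine, whose benzylic α-hydrogens are acidified by the N–N=O group, and base-mediated epimerisation under thermodynamic control should move the C7 aryl group to the axial position, which removes its allylic 1,3-strain with the planar nitrosamine and its syn-pentane contact with the equatorial ketal oxygen, while C6 stays equatorial because a second axial aryl group would collide with the first, and the bridgeheads are not touched.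

**Step 6**
Reactants: 12 the trans nitrosamine
Product: 13 trans amine: C3-ketal 3-azabicyclo[3.3.1]nonan-9-one with equatorial 3,4-dimethoxyphenyl on C6 and axial 3,5-dimethoxyphenyl on C7
Conditions: Raney Ni, H2 (1 atm), EtOH, 23 °C
Reagents that add atoms: none
Why: Hydrogenolysis of the N–N bond of the nitrosamine returns the secondary amine, the α-branched benzylic C–N bonds, the ketal and the hindered non-enolisable ketone should react far more slowly, and no stereocentre is touched.

**Step 7**
Reactants: 13 the trans amine
Product: 17 C3-ketal 6-endo-(3,4-dimethoxyphenyl)-7-exo-(3,5-dimethoxyphenyl)bicyclo[3.2.1]octan-8-one, via hydrazide adduct 14 (not isolated), via isodiazene 15 (not isolated), via 1,5-diradical 16 (not isolated)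
Conditions: N-(benzyloxy)-N-(pivaloyloxy)-4-(trifluoromethyl)benzamide (1.5 equiv), THF, 45 °C
Reagents that add atoms: none
Why: The amine attacks the amide nitrogen with loss of pivalate, the N-alkoxy-N-acyl hydrazine 14 expels benzyl 4-(trifluoromethyl)benzoate in a HERON-type shift, and the isodiazene 15 loses N2 to the doubly benzylic 1,5-diradical 16, which collapses to the C6–C7 bond; the closest known reaction type is the nitrogen deletion of benzylic secondary amines, including the configuration-retaining contraction of 2,6-diarylpiperidine isodiazenes to 1,2-diarylcyclopentanes. The five-membered ring C4–C8–C5–C6–C7 closes by radical–radical recombination between two centres held syn-axial on the cyclohexanone, about 2.5 Å apart, so recombination should outrun C–C rotation and disproportionation. C6 keeps its equatorial aryl group, which becomes endo, and C7 keeps its axial aryl group, which becomes exo, both by least-motion collapse, so the trans relationship fixed in step 5 is carried over. The selectivity needed is for the C6-endo, C7-exo isomer over the cis isomers, and it is secured twice: by the 2,4-trans configuration of 13 and, should a radical centre turn before bonding, by the C3 ketal oxygen that blocks the endo sector at C7 and by the eclipsing a cis pair would suffer. Hydrogen transfer to an arylidene ketone is disfavoured because the hydrogens on C4 and C5 point away from the opposite radical centre, and the non-enolisable C8 ketone and the ketal are inert to the neutral conditions.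

**Step 8**
Reactants: 17 the ketal ketone
Product: 18 6-endo-(3,4-dimethoxyphenyl)-7-exo-(3,5-dimethoxyphenyl)bicyclo[3.2.1]octane-3,8-dione (core numbering)
Conditions: 1 M HCl (aq), THF, 23 °C
Reagents that add atoms: water, O
Why: Acid-catalysed ketal hydrolysis through the C3 oxocarbenium ion unmasks the ketone, and the product can neither lose an oxygen by β-elimination nor enolise between the two carbonyl groups because C4 is a bridgehead.

**Step 9**
Reactants: 18 the dione
Product: 20 C1=C2 enedione (C3 and C8 ketones), via trimethylsilyl enol ether 19 (not isolated)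
Conditions: LiN(SiMe3)2 (1.2 equiv), Me3SiCl (1.5 equiv), THF, −78 °C; then Pd(OAc)2 (1.1 equiv), MeCN, 23 °C
Reagents that add atoms: none
Why: Saegusa–Ito dehydrogenation, in which the C3 ketone can enolise only toward C2 because C4 is a bridgehead and C8 has no removable α-hydrogen, and β-hydride elimination from the palladium enolate places the double bond between C1 and C2.

**Step 10**
Reactants: 20 the enedione
Product: 21 C8 alcohol of the enone, hydroxyl syn to the C6–C7 bridge
Conditions: NaBH4 (1.0 equiv), MeOH/CH2Cl2 (1:1), −78 °C
Reagents that add atoms: none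
Why: Chemoselective borohydride reduction, in which the saturated, angle-strained C8 ketone should react faster than the conjugated C3 carbonyl, and hydride should arrive from the face of the now flat C1–C2–C3 bridge because the other face is shielded by the exo C7 aryl group, so the hydroxyl ends up syn to the C6–C7 bridge and away from C1.

**Step 11**
Reactants: 21 the hydroxy enone
Product: 22 C8 tert-butyldimethylsilyl ether of the enone
Conditions: t-BuMe2SiOTf (1.3 equiv), 2,6-lutidine (2 equiv), CH2Cl2, −78 to 0 °C
Reagents that add atoms: tert-butyldimethylsilyl trifluoromethanesulfonate, CC(C)(C)[Si](C)(C)OS(=O)(=O)C(F)(F)F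
Why: Silylation of the hindered secondary alcohol with the silyl triflate masks C8 as an ether that tolerates the alkoxide of step 12 and the organometallic of step 14 and prevents a retro-aldol opening between C8 and C4.

**Step 12**
Reactants: 22 the silyloxy enone
Product: 24 C1-hydroxy C3-ketone (C1 hydroxyl syn to C8), via C1 boronate 23 (not isolated)
Conditions: CuCl (5 mol %), Xantphos (5 mol %), NaOt-Bu (10 mol %), B2pin2 (1.2 equiv), MeOH (2 equiv), THF, 23 °C; then NaBO3·4H2O (5 equiv), THF/H2O, 23 °C
Reagents that add atoms: sodium perborate, [Na+].[O-]OB=O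
Why: Copper-catalysed conjugate borylation should place boron on C1 from the face syn to C8, where only the C8 hydrogen projects and the other face is covered by the endo C6 aryl group, and perborate oxidation replaces boron by hydroxyl with retention, giving a carbinol whose configuration is irrelevant because it is oxidised in step 16.

**Step 13**
Reactants: 25 (E)-3,4-dimethoxycinnamic acid
Product: 26 (E)-4-(2-bromovinyl)-1,2-dimethoxybenzene
Conditions: N-bromosuccinimide (1.1 equiv), LiOAc (0.1 equiv), MeCN/H2O (97:3), 23 °C
Reagents that add atoms: N-bromosuccinimide, O=C1CCC(=O)N1Br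
Why: Catalytic Hunsdiecker-type bromodecarboxylation of an electron-rich cinnamic acid, in which bromonium formation and decarboxylative opening anti to bromine should give the E-bromostyrene.

**Step 14**
Reactants: 26 the bromostyrene; 24 the hydroxy ketone
Product: 28 C1,C3-diol with (E)-3,4-dimethoxystyryl on C3 and silyl ether on C8, via styryllithium 27 (not isolated)
Conditions: t-BuLi (7 equiv), 26 (3.5 equiv), Et2O, −78 °C; CeCl3 (3.5 equiv), THF, −78 °C; then 24, −78 to −40 °C; aq NH4Cl
Reagents that add atoms: none
Why: Lithium–bromine exchange keeps the alkene geometry, transmetalation gives a weakly basic organocerium reagent, and after the first equivalent has formed the C1 alkoxide the 1,2-addition to the C3 ketone should occur from the face of the C6–C7 bridge, where C7 presents only hydrogen, giving a tertiary carbinol whose configuration is lost again in step 17.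

**Step 15**
Reactants: 28 the silyl ether diol
Product: 29 C1,C3,C8-triol
Conditions: Bu4NF (1.5 equiv), THF, 23 °C
Reagents that add atoms: none
Why: Fluoride-mediated desilylation frees the C8 hydroxyl, and because no carbonyl group is present the basic fluoride cannot trigger a retro-aldol cleavage.

**Step 16**
Reactants: 29 the triol
Product: 30 C3-hydroxy C1,C8-dione
Conditions: Dess–Martin periodinane (3 equiv), pyridine (6 equiv), CH2Cl2, 0 to 23 °C
Reagents that add atoms: none
Why: Dess–Martin oxidation converts both secondary carbinols (C1 and C8) into ketones and leaves the tertiary C3 carbinol, and the buffered, non-basic medium should avoid retro-aldol cleavage, while C5 between the two carbonyl groups cannot enolise because it is a bridgehead.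

**Step 17**
Reactants: 30 the hydroxy dione
Product: 31 hexa-O-methyljezonodione
Conditions: methyl N-(triethylammoniumsulfonyl)carbamate (2.5 equiv), THF, 50 °C
Reagents that add atoms: none
Why: Burgess dehydration by syn elimination of the tertiary sulfamate, in which only a C2 hydrogen can be lost because C4 is a bridgehead, gives the C2=C3 dienone conjugated with C1 without a free cation next to the electron-rich arenes.

**Step 18**
Reactants: 31 hexa-O-methyljezonodione
Product: 32 jezonodione
Conditions: BBr3 (12 equiv), CH2Cl2, −78 to 0 °C; then MeOH, H2O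
Reagents that add atoms: none
Why: Lewis acid-mediated demethylation of the six aryl methyl ethers should free the catechol and resorcinol units, and no stereocentre can epimerise because C4 and C5 are bridgeheads and C6 and C7 are not α to a carbonyl group.

**Compound list**
1 | (S)-2-methylpropane-2-sulfinamide | CC(C)(C)[S@](=O)N | starting material
2 | 3,4-dimethoxybenzaldehyde | COc1ccc(C=O)cc1OC | starting material
3 | (S,E)-N-(3,4-dimethoxybenzylidene)-2-methylpropane-2-sulfinamide | CC(C)(C)[S@](=O)/N=C/c1ccc(OC)c(OC)c1 | intermediate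
4 | 1,4-dioxaspiro[4.5]decan-7-one | O=C1CCCC2(C1)OCCO2 | starting material
5 | lithium 1,4-dioxaspiro[4.5]dec-7-en-7-olate | [Li+].[O-]C1=CCCC2(C1)OCCO2 | intermediate
6 | (S)-N-[(R)-(3,4-dimethoxyphenyl)(7-oxo-1,4-dioxaspiro[4.5]decan-8-yl)methyl]-2-methylpropane-2-sulfinamide, ketone α-centre as epimer mixture | CC(C)(C)[S@](=O)N[C@@H](c1ccc(OC)c(OC)c1)C1CCC2(CC1=O)OCCO2 | intermediate
7 | (R)-(3,4-dimethoxyphenyl)(7-oxo-1,4-dioxaspiro[4.5]decan-8-yl)methanaminium chloride | [Cl-].[NH3+][C@@H](c1ccc(OC)c(OC)c1)C1CCC2(CC1=O)OCCO2 | intermediate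
8 | 3,5-dimethoxybenzaldehyde | COc1cc(C=O)cc(OC)c1 | starting material
9 | (E)-N-(3,5-dimethoxybenzylidene) imine of the free amine of 7 | COc1cc(/C=N/[C@@H](c2ccc(OC)c(OC)c2)C2CCC3(CC2=O)OCCO3)cc(OC)c1 | intermediate
10 | cis amine: C3-ketal 3-azabicyclo[3.3.1]nonan-9-one, C6 aryl equatorial, C7 aryl equatorial | C1CC3(OCCO3)[C@@H]2C(=O)[C@H]1[C@H](c4ccc(OC)c(OC)c4)N[C@@H]2c5cc(OC)cc(OC)c5 | intermediate
11 | cis nitrosamine: N-nitroso derivative of 10 | C1CC3(OCCO3)[C@@H]2C(=O)[C@H]1[C@H](c4ccc(OC)c(OC)c4)N(N=O)[C@@H]2c5cc(OC)cc(OC)c5 | intermediate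
12 | trans nitrosamine: C6 aryl equatorial, C7 aryl axial | C1CC3(OCCO3)[C@@H]2C(=O)[C@H]1[C@H](c4ccc(OC)c(OC)c4)N(N=O)[C@H]2c5cc(OC)cc(OC)c5 | intermediate
13 | trans amine: C3-ketal 3-azabicyclo[3.3.1]nonan-9-one, C6 aryl equatorial, C7 aryl axial | C1CC3(OCCO3)[C@@H]2C(=O)[C@H]1[C@H](c4ccc(OC)c(OC)c4)N[C@H]2c5cc(OC)cc(OC)c5 | intermediate
14 | N-(benzyloxy)-N-[4-(trifluoromethyl)benzoyl]amino derivative of 13 | C1CC3(OCCO3)[C@@H]2C(=O)[C@H]1[C@H](c4ccc(OC)c(OC)c4)N(N(OCc6ccccc6)C(=O)c7ccc(C(F)(F)F)cc7)[C@H]2c5cc(OC)cc(OC)c5 | intermediate
15 | isodiazene (1,1-diazene) of 13 | C1CC3(OCCO3)[C@@H]2C(=O)[C@H]1[C@H](c4ccc(OC)c(OC)c4)[N+](=[N-])[C@H]2c5cc(OC)cc(OC)c5 | intermediate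
16 | 1,5-diradical: cis-2,6-bis(arylmethyl radical) of the ketal cyclohexanone | C1CC3(OCCO3)[C@@H]([CH]c5cc(OC)cc(OC)c5)C(=O)[C@H]1[CH]c4ccc(OC)c(OC)c4 | intermediate
17 | C3-ketal 6-endo-(3,4-dimethoxyphenyl)-7-exo-(3,5-dimethoxyphenyl)bicyclo[3.2.1]octan-8-one (core numbering) | C1CC3(OCCO3)[C@@H]2C(=O)[C@H]1[C@H](c4ccc(OC)c(OC)c4)[C@H]2c5cc(OC)cc(OC)c5 | intermediate
18 | 6-endo,7-exo-diaryl bicyclo[3.2.1]octane-3,8-dione (core numbering) | C1CC(=O)[C@@H]2C(=O)[C@H]1[C@H](c4ccc(OC)c(OC)c4)[C@H]2c5cc(OC)cc(OC)c5 | intermediate
19 | C3 trimethylsilyl enol ether (C2=C3) of 18 | C1C=C(O[Si](C)(C)C)[C@@H]2C(=O)[C@H]1[C@H](c4ccc(OC)c(OC)c4)[C@H]2c5cc(OC)cc(OC)c5 | intermediate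
20 | C1=C2 enedione (C3 and C8 ketones) | C1=CC(=O)[C@@H]2C(=O)[C@H]1[C@H](c4ccc(OC)c(OC)c4)[C@H]2c5cc(OC)cc(OC)c5 | intermediate
21 | C8 alcohol of the C1=C2 enone, hydroxyl syn to the C6–C7 bridge | C1=CC(=O)[C@@H]2[C@@H](O)[C@H]1[C@H](c4ccc(OC)c(OC)c4)[C@H]2c5cc(OC)cc(OC)c5 | intermediate
22 | C8 tert-butyldimethylsilyl ether of 21 | C1=CC(=O)[C@@H]2[C@@H](O[Si](C)(C)C(C)(C)C)[C@H]1[C@H](c4ccc(OC)c(OC)c4)[C@H]2c5cc(OC)cc(OC)c5 | intermediate
23 | C1 pinacol boronate (boron syn to C8) of the C3 ketone | [C@@H]1(B6OC(C)(C)C(C)(C)O6)CC(=O)[C@@H]2[C@@H](O[Si](C)(C)C(C)(C)C)[C@H]1[C@H](c4ccc(OC)c(OC)c4)[C@H]2c5cc(OC)cc(OC)c5 | intermediate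
24 | C1-hydroxy C3-ketone with C8 silyl ether (C1 hydroxyl syn to C8) | [C@@H]1(O)CC(=O)[C@@H]2[C@@H](O[Si](C)(C)C(C)(C)C)[C@H]1[C@H](c4ccc(OC)c(OC)c4)[C@H]2c5cc(OC)cc(OC)c5 | intermediate
25 | (E)-3,4-dimethoxycinnamic acid | COc1ccc(/C=C/C(=O)O)cc1OC | starting material
26 | (E)-4-(2-bromovinyl)-1,2-dimethoxybenzene | COc1ccc(/C=C/Br)cc1OC | intermediate
27 | (E)-2-(3,4-dimethoxyphenyl)vinyllithium | COc1ccc(/C=C/[Li])cc1OC | intermediate
28 | C1,C3-diol with (E)-3,4-dimethoxystyryl on C3 and C8 silyl ether | [C@@H]1(O)C[C@@](O)(/C=C/c6ccc(OC)c(OC)c6)[C@@H]2[C@@H](O[Si](C)(C)C(C)(C)C)[C@H]1[C@H](c4ccc(OC)c(OC)c4)[C@H]2c5cc(OC)cc(OC)c5 | intermediate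
29 | C1,C3,C8-triol with (E)-3,4-dimethoxystyryl on C3 | [C@@H]1(O)C[C@@](O)(/C=C/c6ccc(OC)c(OC)c6)[C@@H]2[C@@H](O)[C@H]1[C@H](c4ccc(OC)c(OC)c4)[C@H]2c5cc(OC)cc(OC)c5 | intermediate
30 | C3-hydroxy C1,C8-dione with (E)-3,4-dimethoxystyryl on C3 | O=C1C[C@@](O)(/C=C/c6ccc(OC)c(OC)c6)[C@@H]2C(=O)[C@H]1[C@H](c4ccc(OC)c(OC)c4)[C@H]2c5cc(OC)cc(OC)c5 | intermediate
31 | hexa-O-methyljezonodione | O=C1C=C(/C=C/c6ccc(OC)c(OC)c6)[C@@H]2C(=O)[C@H]1[C@H](c4ccc(OC)c(OC)c4)[C@H]2c5cc(OC)cc(OC)c5 | intermediate
32 | jezonodione | O=C1C=C(/C=C/c2ccc(O)c(O)c2)[C@@H]2C(=O)[C@H]1[C@H](c1ccc(O)c(O)c1)[C@H]2c1cc(O)cc(O)c1 | target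

**Totals**
Total step count: 18. Longest linear sequence: 17 steps (steps 1–12 and 14–18; step 13 is a one-step side branch).

**Steps most likely to fail**

Step 7. The nitrogen of 13 is flanked by two aryl-branched carbons, so nitrogen transfer from the anomeric amide may be slow, or the isodiazene may be diverted before N2 is lost. The fallback sets out from nitrosamine 12 and generates the same isodiazene by oxidation instead of nitrogen transfer. Reduction of 12 with Zn dust and NH4Cl in MeOH/H2O should give the 1-amino amine F1. Oxidation of F1 with HgO in EtOH at 60 °C should form isodiazene 15, which collapses through 16. The fallback comes back to the route at 17.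

Step 5. Reprotonation of the α-nitrosamino carbanion may occur only from the open face, so that no net epimerisation takes place, or the base may cause loss of the nitroso group. The fallback sets out from cis amine 10 and corrects C7 after the ring contraction. Treatment of 10 under the conditions of step 7 should give the hydrazide adduct F2 and the cis isodiazene F3. F3 should lose N2 and close with retention, through 16, to the all-endo cis-diaryl ketone F4. Reversible hydrogen-atom transfer at the benzylic C7–H, with (n-Bu4N)4W10O32 (2 mol %), a diaryl disulfide cocatalyst and 390 nm light in MeCN, should then equilibrate F4 to the exo C7 isomer. This isomer is favoured because it relieves the aryl–aryl eclipsing and the contact of the endo C7 aryl group with the C3 ketal. The fallback comes back to the route at 17.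

Step 4. Bond formation at C4, next to the quaternary ketal carbon, may lose out to β-elimination of a ketal oxygen, and reversible Mannich steps may erode the enantiomeric purity. The fallback sets out from sulfinamide 6 and closes the ring by C–N instead of C–C bond formation. Double deprotonation of 6 with lithium diisopropylamide (2.2 equiv) at −78 °C and addition of 8 should give the aldol adduct F5. Mesylation with MsCl and Et3N followed by DBU should give the arylidene ketone F6. HCl in cyclopentyl methyl ether should give the ammonium chloride F7. K2CO3 in MeOH should free the amine, which should close by 6-endo aza-Michael addition, with protonation at C4 on the only face the bicycle allows. The C7 configuration is again left to step 5. The fallback comes back to the route at 10.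

**Further compounds**
F1 | step 7 | 1-amino derivative of trans amine 13 | C1CC3(OCCO3)[C@@H]2C(=O)[C@H]1[C@H](c4ccc(OC)c(OC)c4)N(N)[C@H]2c5cc(OC)cc(OC)c5
F2 | step 5 | N-(benzyloxy)-N-[4-(trifluoromethyl)benzoyl]amino derivative of cis amine 10 | C1CC3(OCCO3)[C@@H]2C(=O)[C@H]1[C@H](c4ccc(OC)c(OC)c4)N(N(OCc6ccccc6)C(=O)c7ccc(C(F)(F)F)cc7)[C@@H]2c5cc(OC)cc(OC)c5
F3 | step 5 | isodiazene of cis amine 10 | C1CC3(OCCO3)[C@@H]2C(=O)[C@H]1[C@H](c4ccc(OC)c(OC)c4)[N+](=[N-])[C@@H]2c5cc(OC)cc(OC)c5
F4 | step 5 | C3-ketal 6-endo-(3,4-dimethoxyphenyl)-7-endo-(3,5-dimethoxyphenyl)bicyclo[3.2.1]octan-8-one | C1CC3(OCCO3)[C@@H]2C(=O)[C@H]1[C@H](c4ccc(OC)c(OC)c4)[C@@H]2c5cc(OC)cc(OC)c5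
F5 | step 4 | aldol adduct of 6 with 8 at the ketal-flanked α-carbon (diastereomer mixture) | CC(C)(C)[S@](=O)N[C@@H](c1ccc(OC)c(OC)c1)C2CCC3(OCCO3)C(C(O)c4cc(OC)cc(OC)c4)C2=O
F6 | step 4 | 3,5-dimethoxybenzylidene ketone from F5 (either alkene isomer) | CC(C)(C)[S@](=O)N[C@@H](c1ccc(OC)c(OC)c1)C2CCC3(OCCO3)C(=Cc4cc(OC)cc(OC)c4)C2=O
F7 | step 4 | ammonium chloride of the desulfinylated arylidene ketone | [Cl-].[NH3+][C@@H](c1ccc(OC)c(OC)c1)C2CCC3(OCCO3)C(=Cc4cc(OC)cc(OC)c4)C2=O
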